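**Retrosynthetic overview**
1. Target 35 is methyl 8β-acetoxy-3β-[(E)-3-methylpent-2-enoyloxy]eudesma-4,11(13)-dien-12-oate; the O3 and O8 esters, the C12 methyl ester with the C13 methylene, and the C15 methyl are late operations on the 4-bromo-3-oxo-Δ4 8β,12-lactone 20.
2. Feature: C4 is the only ring A carbon between the C3 carbonyl carbon and the ring-fusion carbon C5, and it is sp2 without a stereocentre. Removing it from 20 leaves a cyclopentanone (C1–C2–C3–C5–C10) fused to ring B, whose C3=C5 silyl enol ether 17 takes C4 back from dibromocarbene (C3–C4 and C4–C5 formed, C3–C5 broken).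
3. The enol ether is not made by equilibration: ring A is closed as a cyclopentanone by a carbene-catalysed benzoin reaction (C3 aldehyde onto C5 ketone), the ketol is dehydrated to the C5=C6 enone, and 1,4-hydrosilylation places the double bond at C3=C5 (carried as the triethylsilyl ether).
4. Ring B is bought as a cyclohexenone ketal: transfer hydrogenation sets C8, the C8 silyl ether steers the C1–C3 arm to the opposite face of C10, and a malonate tethered on O8 adds to C7 to give the cis lactone.
5. Ring order: ring B (present from the start), γ-lactone, ring A as a five-membered ring, ring A enlarged to six.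

Key step: step 13

Assumption: 1 and geometrically pure (E)-3-methylpent-2-enoic acid (34) are bought; intermediates carry the eudesmane atom numbers of the target (C14 angular methyl, C15 methyl on C4, β is the face of C14); if step 1 leaves some of the wrong enantiomer, the keto lactone 13 would be recrystallised.

**Route**

Step 1
Reactants: 1 1,4-dioxaspiro[4.5]dec-6-en-8-one
Product: 2 (8R)-1,4-dioxaspiro[4.5]dec-6-en-8-ol
Conditions: RuCl[(R,R)-TsDPEN](p-cymene) (1 mol%), HCO2Na, n-Bu4NCl, CH2Cl2/H2O, 25 °C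
Reagents that add atoms: none
Why: Noyori asymmetric transfer hydrogenation reduces the enone carbonyl 1,2 under catalyst control, the alkene playing the part of the aryl group in the usual CH/π model, so the (R,R)-ligand should set C8 as R (the mirror-image ligand would be taken if the sense proved opposite).

Step 2
Reactants: 2 (8R)-1,4-dioxaspiro[4.5]dec-6-en-8-ol
Product: 3 (8R)-8-(tert-butyldimethylsilyloxy)-1,4-dioxaspiro[4.5]dec-6-ene
Conditions: TBSCl, imidazole, DMF, 25 °C
Reagents that add atoms: tert-butyl(chloro)dimethylsilane, CC(C)(C)[Si](C)(C)Cl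
Why: Silyl ether formation on the secondary allylic alcohol installs the bulky group that later shields one face of ring B.

Step 3
Reactants: 3 (8R)-8-(tert-butyldimethylsilyloxy)-1,4-dioxaspiro[4.5]dec-6-ene
Product: 4 (4R)-4-(tert-butyldimethylsilyloxy)cyclohex-2-en-1-one
Conditions: PPTS, acetone/H2O (10:1), 55 °C
Reagents that add atoms: water, O
Why: Mild acid-catalysed acetal hydrolysis frees the ketone in conjugation with the alkene without touching the silyl ether or the C8 stereocentre.

Step 4
Reactants: 4 (4R)-4-(tert-butyldimethylsilyloxy)cyclohex-2-en-1-one; 5 iodomethane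
Product: 6 (4R,6R)-4-(tert-butyldimethylsilyloxy)-6-methylcyclohex-2-en-1-one
Conditions: LiN(i-Pr)2, THF, −78 °C; MeI, −78 → −30 °C
Reagents that add atoms: iodomethane (5), CI
Why: Kinetic deprotonation at the α′-carbon C10 and enolate alkylation should give mainly the trans isomer, but the configuration at C10 does not matter because the centre is enolised again in step 5.

Step 5
Reactants: 6 (4R,6R)-4-(tert-butyldimethylsilyloxy)-6-methylcyclohex-2-en-1-one; 7 3-bromoprop-1-yne
Product: 8 (4R,6R)-4-(tert-butyldimethylsilyloxy)-6-methyl-6-(prop-2-yn-1-yl)cyclohex-2-en-1-one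
Conditions: LiN(i-Pr)2, THF, −78 °C; propargyl bromide, DMPU, −78 → −20 °C
Reagents that add atoms: 3-bromoprop-1-yne (7), C#CCBr
Why: Enolate alkylation of the cross-conjugated lithium enolate should occur on the face opposite the pseudo-axial C8 silyloxy group, so the propargyl group (C1–C3) enters α and the methyl C14 is left cis to O8, which sets the quaternary C10 as R.

Step 6
Reactants: 8 (4R,6R)-4-(tert-butyldimethylsilyloxy)-6-methyl-6-(prop-2-yn-1-yl)cyclohex-2-en-1-one
Product: 9 (4R,6R)-4-hydroxy-6-methyl-6-(prop-2-yn-1-yl)cyclohex-2-en-1-one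
Conditions: HF·pyridine, THF, 0 → 25 °C
Reagents that add atoms: none
Why: Fluoride-mediated desilylation under non-basic conditions frees O8 without the base-induced isomerisation to which γ-hydroxy enones are prone.

Step 7
Reactants: 9 (4R,6R)-4-hydroxy-6-methyl-6-(prop-2-yn-1-yl)cyclohex-2-en-1-one; 10 methyl 3-chloro-3-oxopropanoate
Product: 12 methyl (3aR,6R,7aR)-6-methyl-2,5-dioxo-6-(prop-2-yn-1-yl)octahydro-1-benzofuran-3-carboxylate (C3 epimers), via malonate ester 11 (not isolated)
Conditions: methyl malonyl chloride, pyridine, CH2Cl2, 0 °C; then DBU, 25 °C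
Reagents that add atoms: methyl 3-chloro-3-oxopropanoate (10), COC(=O)CC(Cl)=O
Why: O-Acylation followed by intramolecular Michael addition (5-exo-trig) of the malonate carbanion to the enone β-carbon C7 forms C7–C11, and because the nucleophile is tethered to the β-oxygen on C8 it can only reach the β-face of C7, which sets the cis ring fusion (C7 R); C11 is an epimeric centre removed in step 8.

Step 8
Reactants: 12 methyl (3aR,6R,7aR)-6-methyl-2,5-dioxo-6-(prop-2-yn-1-yl)octahydro-1-benzofuran-3-carboxylate
Product: 13 (3aR,6R,7aR)-6-methyl-6-(prop-2-yn-1-yl)hexahydro-1-benzofuran-2,5-dione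
Conditions: LiCl, DMSO/H2O, 140 °C
Reagents that add atoms: none
Why: Krapcho demethoxycarbonylation (chloride attack at the ester methyl, then loss of CO2 from the malonate-type carboxylate) removes the auxiliary ester and leaves ketone, lactone and alkyne untouched.

Step 9
Reactants: 13 (3aR,6R,7aR)-6-methyl-6-(prop-2-yn-1-yl)hexahydro-1-benzofuran-2,5-dione
Product: 14 3-[(3aR,6R,7aR)-6-methyl-2,5-dioxooctahydro-1-benzofuran-6-yl]propanal
Conditions: [CpRu(MeCN)3]PF6 (5 mol%), 5,5′-bis(trifluoromethyl)-2,2′-bipyridine (5 mol%), NMP/H2O (4:1), 25 °C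
Reagents that add atoms: water, O
Why: Ruthenium-catalysed anti-Markovnikov hydration of the terminal alkyne (through a metal vinylidene) gives the C3 aldehyde under neutral conditions, in which the 1,5-keto aldehyde should not undergo aldol reactions.

Step 10
Reactants: 14 3-[(3aR,6R,7aR)-6-methyl-2,5-dioxooctahydro-1-benzofuran-6-yl]propanal
Product: 15 (3aR,4aR,7aR,8aR)-4a-hydroxy-7a-methyloctahydro-2H-indeno[5,6-b]furan-2,5(3H)-dione (C3 ketone with 5β-hydroxyl)
Conditions: 2-(pentafluorophenyl)-6,7-dihydro-5H-pyrrolo[2,1-c][1,2,4]triazol-2-ium tetrafluoroborate (20 mol%), Et3N (20 mol%), THF, 40 °C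
Reagents that add atoms: none
Why: N-Heterocyclic-carbene-catalysed intramolecular crossed aldehyde–ketone benzoin reaction, in which the Breslow intermediate at C3 adds 5-exo to the C5 ketone, closes ring A as a cyclopentanone; the tether on the α-face of C10 should place the new hydroxyl cis to C14, but this centre is destroyed in step 11.

Step 11
Reactants: 15 (3aR,4aR,7aR,8aR)-4a-hydroxy-7a-methyloctahydro-2H-indeno[5,6-b]furan-2,5(3H)-dione
Product: 16 (3aS,7aR,8aR)-7a-methyl-3a,6,7,7a,8,8a-hexahydro-2H-indeno[5,6-b]furan-2,5(3H)-dione (C3 enone with C5=C6)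
Conditions: SOCl2, pyridine, CH2Cl2, −10 → 0 °C
Reagents that add atoms: none
Why: Dehydration of the tertiary α-ketol through its chlorosulfite (base-induced elimination) can only go towards C6, since C10 is quaternary and C3 is a carbonyl carbon, which gives the C5=C6 enone.

Step 12
Reactants: 16 (3aS,7aR,8aR)-7a-methyl-3a,6,7,7a,8,8a-hexahydro-2H-indeno[5,6-b]furan-2,5(3H)-dione
Product: 17 (3aR,7aR,8aR)-7a-methyl-5-(triethylsilyloxy)-3,3a,4,6,7,7a,8,8a-octahydro-2H-indeno[5,6-b]furan-2-one (triethylsilyl enol ether of the cis-lactone hydrindanone)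
Conditions: Et3SiH, RhCl(PPh3)3 (2 mol%), THF, 50 °C
Reagents that add atoms: triethylsilane, CC[SiH](CC)CC
Why: Rhodium-catalysed 1,4-hydrosilylation of the enone delivers hydrogen to C6 and silicon to oxygen, so the silyl enol ether is formed with its double bond necessarily at C3=C5, and no stereocentre is involved.

Step 13
Reactants: 17 (3aR,7aR,8aR)-7a-methyl-5-(triethylsilyloxy)-3,3a,4,6,7,7a,8,8a-octahydro-2H-indeno[5,6-b]furan-2-one; 18 bromoform
Product: 20 4-bromo-3-oxo-13,15-dinoreudesm-4-en-8β,12-olide, via siloxy dibromocyclopropane 19 (not isolated)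
Conditions: CHBr3, KOt-Bu, pentane, −20 → 25 °C; filter; toluene, 60 °C
Reagents that add atoms: bromoform (18), BrC(Br)Br
Why: KOt-Bu removes HBr from bromoform to give dibromocarbene, which adds in a concerted [2+1] fashion to the electron-rich C3=C5 enol ether of 17 and so forms C3–C4 and C4–C5 (19). In 19 the oxygen lone pair assists ionisation of the bromide that lies syn to the five-membered ring while the C3–C5 bond opens in a disrotatory cyclopropyl-to-allyl electrocyclic process, and bromide then takes the silyl group from the oxygen-stabilised allyl cation to leave the C3 ketone conjugated with C4(Br)=C5. The closest known reaction type is the dihalocarbene one-carbon ring expansion of cyclic silyl enol ethers to 2-halocycloalk-2-enones, of which a tetrasubstituted ring-fusion enol ether is a hindered member. Ring A is closed by enlargement and not by cyclisation: the five-membered ring C1–C2–C3–C5–C10 takes up C4 and becomes six-membered. No stereocentre is made or touched, since C3, C4 and C5 all end sp2 and C7, C8 and C10 are remote from the reacting bond. The step needs site selectivity only, and this is secured because step 12 fixed the enol ether double bond at C3=C5 (never C2=C3) and because the molecule holds no other electron-rich alkene, the lactone being inert to the carbene.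

Step 14
Reactants: 20 4-bromo-3-oxo-13,15-dinoreudesm-4-en-8β,12-olide; 21 methylboronic acid
Product: 22 3-oxo-13-noreudesm-4-en-8β,12-olide
Conditions: MeB(OH)2, Pd(OAc)2 (5 mol%), SPhos (10 mol%), K3PO4, toluene/H2O (10:1), 80 °C
Reagents that add atoms: methylboronic acid (21), CB(O)O
Why: Suzuki–Miyaura coupling of the α-bromo enone (an electron-poor alkenyl bromide) with methylboronic acid replaces bromine by the C15 methyl with the double bond held at C4=C5.

Step 15
Reactants: 22 3-oxo-13-noreudesm-4-en-8β,12-olide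
Product: 23 3β-hydroxy-13-noreudesm-4-en-8β,12-olide
Conditions: NaBH4, CeCl3·7H2O, MeOH, −40 °C
Reagents that add atoms: none
Why: Luche 1,2-reduction of the enone, in which hydride attacks C3 axially from the α-face, away from the axial C14 methyl, should give the equatorial 3β-alcohol (C3 S), as is usual for 4-en-3-ones with an angular methyl.

Step 16
Reactants: 23 3β-hydroxy-13-noreudesm-4-en-8β,12-olide
Product: 24 3β-(tert-butyldimethylsilyloxy)-13-noreudesm-4-en-8β,12-olide
Conditions: TBSCl, imidazole, DMF, 40 °C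
Reagents that add atoms: tert-butyl(chloro)dimethylsilane, CC(C)(C)[Si](C)(C)Cl
Why: Silyl ether formation protects the allylic C3 hydroxyl against the strong base of step 17 and keeps O3 distinct from O8 for the later acylations.

Step 17
Reactants: 24 3β-(tert-butyldimethylsilyloxy)-13-noreudesm-4-en-8β,12-olide; 25 dimethyl(methylidene)ammonium iodide; 5 iodomethane
Product: 28 3β-(tert-butyldimethylsilyloxy)eudesma-4,11(13)-dien-8β,12-olide, via Mannich base 26 (not isolated), via trimethylammonium iodide 27 (not isolated)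
Conditions: LiN(i-Pr)2, THF, −78 °C; Me2N=CH2 I, −78 → 25 °C; then MeI, MeOH, 25 °C; then NaHCO3, CH2Cl2/H2O, 25 °C
Reagents that add atoms: dimethyl(methylidene)ammonium iodide (25), C=[N+](C)C.[I-]
Why: α-Methylenation of the lactone by Mannich reaction of its lithium enolate with the iminium salt, N-methylation and Hofmann-type β-elimination of trimethylamine installs C13; the C11 centre of 26 and 27 is lost in the elimination.

Step 18
Reactants: 28 3β-(tert-butyldimethylsilyloxy)eudesma-4,11(13)-dien-8β,12-olide; 5 iodomethane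
Product: 30 methyl 8β-hydroxy-3β-(tert-butyldimethylsilyloxy)eudesma-4,11(13)-dien-12-oate, via potassium carboxylate 29 (not isolated)
Conditions: KOH, THF/H2O, 25 °C; concentrate; MeI, DMF, 25 °C
Reagents that add atoms: potassium hydroxide, [K+].[OH-]; iodomethane (5), CI
Why: Saponification of the lactone and SN2 O-methylation of the carboxylate in the same flask, without acidification, gives the methyl ester while the cis-hydroxy acid is never free to re-close.

Step 19
Reactants: 30 methyl 8β-hydroxy-3β-(tert-butyldimethylsilyloxy)eudesma-4,11(13)-dien-12-oate; 31 acetic anhydride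
Product: 32 methyl 8β-acetoxy-3β-(tert-butyldimethylsilyloxy)eudesma-4,11(13)-dien-12-oate
Conditions: Ac2O, DMAP, pyridine, CH2Cl2, 0 → 25 °C (on crude 30)
Reagents that add atoms: acetic anhydride (31), CC(=O)OC(C)=O
Why: Nucleophile-catalysed acetylation (DMAP acyl transfer) of the axial 8β-hydroxyl, run directly on crude 30, fixes the open form.

Step 20
Reactants: 32 methyl 8β-acetoxy-3β-(tert-butyldimethylsilyloxy)eudesma-4,11(13)-dien-12-oate
Product: 33 methyl 8β-acetoxy-3β-hydroxyeudesma-4,11(13)-dien-12-oate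
Conditions: HF·pyridine, pyridine, THF, 0 → 25 °C
Reagents that add atoms: none
Why: Fluoride-mediated cleavage of the silyl ether under buffered acidic conditions leaves the acetate, the methyl ester and the acrylate intact.

Step 21
Reactants: 33 methyl 8β-acetoxy-3β-hydroxyeudesma-4,11(13)-dien-12-oate; 34 (E)-3-methylpent-2-enoic acid
Product: 35 methyl 8β-acetoxy-3β-[(E)-3-methylpent-2-enoyloxy]eudesma-4,11(13)-dien-12-oate (CNP0118541.1)
Conditions: DCC, DMAP (cat.), CH2Cl2, 0 → 25 °C
Reagents that add atoms: (E)-3-methylpent-2-enoic acid (34), CC/C(C)=C/C(O)=O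
Why: Steglich esterification (carbodiimide activation with DMAP acyl transfer) acylates the 3β-hydroxyl at low temperature without strong base, so the (E)-geometry of the β,β-disubstituted enoate should be kept.

**Compound list**
1 | 1,4-dioxaspiro[4.5]dec-6-en-8-one | O=C1CCC2(OCCO2)C=C1 | starting material
2 | (8R)-1,4-dioxaspiro[4.5]dec-6-en-8-ol | O[C@H]1C=CC2(CC1)OCCO2 | intermediate
3 | (8R)-8-(tert-butyldimethylsilyloxy)-1,4-dioxaspiro[4.5]dec-6-ene | CC(C)(C)[Si](C)(C)O[C@H]1C=CC2(CC1)OCCO2 | intermediate
4 | (4R)-4-(tert-butyldimethylsilyloxy)cyclohex-2-en-1-one | O=C1C=C[C@H](O[Si](C)(C)C(C)(C)C)CC1 | intermediate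
5 | iodomethane | CI | starting material
6 | (4R,6R)-4-(tert-butyldimethylsilyloxy)-6-methylcyclohex-2-en-1-one (trans; C6 epimer carried along) | O=C1C=C[C@H](O[Si](C)(C)C(C)(C)C)C[C@H]1C | intermediate
7 | 3-bromoprop-1-yne | C#CCBr | starting material
8 | (4R,6R)-4-(tert-butyldimethylsilyloxy)-6-methyl-6-(prop-2-yn-1-yl)cyclohex-2-en-1-one | O=C1C=C[C@H](O[Si](C)(C)C(C)(C)C)C[C@@]1(C)CC#C | intermediate
9 | (4R,6R)-4-hydroxy-6-methyl-6-(prop-2-yn-1-yl)cyclohex-2-en-1-one | O=C1C=C[C@H](O)C[C@@]1(C)CC#C | intermediate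
10 | methyl 3-chloro-3-oxopropanoate | COC(=O)CC(Cl)=O | starting material
11 | methyl (1R,5R)-5-methyl-4-oxo-5-(prop-2-yn-1-yl)cyclohex-2-en-1-yl propanedioate | O=C1C=C[C@H](OC(=O)CC(=O)OC)C[C@@]1(C)CC#C | intermediate (not isolated)
12 | methyl (3aR,6R,7aR)-6-methyl-2,5-dioxo-6-(prop-2-yn-1-yl)octahydro-1-benzofuran-3-carboxylate (C3 epimers) | O=C1C[C@@H]2C(C(=O)OC)C(=O)O[C@@H]2C[C@@]1(C)CC#C | intermediate
13 | (3aR,6R,7aR)-6-methyl-6-(prop-2-yn-1-yl)hexahydro-1-benzofuran-2,5-dione | O=C1C[C@@H]2CC(=O)O[C@@H]2C[C@@]1(C)CC#C | intermediate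
14 | 3-[(3aR,6R,7aR)-6-methyl-2,5-dioxooctahydro-1-benzofuran-6-yl]propanal | O=C1C[C@@H]2CC(=O)O[C@@H]2C[C@@]1(C)CCC=O | intermediate
15 | (3aR,4aR,7aR,8aR)-4a-hydroxy-7a-methyloctahydro-2H-indeno[5,6-b]furan-2,5(3H)-dione | O[C@]12C[C@@H]3CC(=O)O[C@@H]3C[C@@]1(C)CCC2=O | intermediate
16 | (3aS,7aR,8aR)-7a-methyl-3a,6,7,7a,8,8a-hexahydro-2H-indeno[5,6-b]furan-2,5(3H)-dione | O=C1CC[C@]2(C)C[C@H]3OC(=O)C[C@H]3C=C12 | intermediate
17 | (3aR,7aR,8aR)-7a-methyl-5-(triethylsilyloxy)-3,3a,4,6,7,7a,8,8a-octahydro-2H-indeno[5,6-b]furan-2-one | CC[Si](CC)(CC)OC1=C2C[C@@H]3CC(=O)O[C@@H]3C[C@@]2(C)CC1 | intermediate (key-step precursor)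
18 | bromoform | BrC(Br)Br | starting material
19 | dibromocarbene adduct of 17 (CBr2 bridging C3 and C5; either face, both converge) | CC[Si](CC)(CC)OC12CC[C@]3(C)C[C@H]4OC(=O)C[C@H]4CC13C2(Br)Br | intermediate (not isolated)
20 | 4-bromo-3-oxo-13,15-dinoreudesm-4-en-8β,12-olide (7R,8R,10R) | O=C1C[C@H]2CC3=C(Br)C(=O)CC[C@]3(C)C[C@H]2O1 | intermediate (key-step product)
21 | methylboronic acid | CB(O)O | starting material
22 | 3-oxo-13-noreudesm-4-en-8β,12-olide | O=C1C[C@H]2CC3=C(C)C(=O)CC[C@]3(C)C[C@H]2O1 | intermediate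
23 | 3β-hydroxy-13-noreudesm-4-en-8β,12-olide | O=C1C[C@H]2CC3=C(C)[C@@H](O)CC[C@]3(C)C[C@H]2O1 | intermediate
24 | 3β-(tert-butyldimethylsilyloxy)-13-noreudesm-4-en-8β,12-olide | O=C1C[C@H]2CC3=C(C)[C@@H](O[Si](C)(C)C(C)(C)C)CC[C@]3(C)C[C@H]2O1 | intermediate
25 | dimethyl(methylidene)ammonium iodide | C=[N+](C)C.[I-] | starting material
26 | 13-(dimethylamino)-3β-(tert-butyldimethylsilyloxy)eudesm-4-en-8β,12-olide (C11 epimers) | O=C1C(CN(C)C)[C@H]2CC3=C(C)[C@@H](O[Si](C)(C)C(C)(C)C)CC[C@]3(C)C[C@H]2O1 | intermediate (not isolated)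
27 | N-methyl quaternary iodide of 26 (13-trimethylammonio lactone) | O=C1C(C[N+](C)(C)C)[C@H]2CC3=C(C)[C@@H](O[Si](C)(C)C(C)(C)C)CC[C@]3(C)C[C@H]2O1.[I-] | intermediate (not isolated)
28 | 3β-(tert-butyldimethylsilyloxy)eudesma-4,11(13)-dien-8β,12-olide | O=C1C(=C)[C@H]2CC3=C(C)[C@@H](O[Si](C)(C)C(C)(C)C)CC[C@]3(C)C[C@H]2O1 | intermediate
29 | potassium 8β-hydroxy-3β-(tert-butyldimethylsilyloxy)eudesma-4,11(13)-dien-12-oate | C=C(C(=O)[O-])[C@H]1CC2=C(C)[C@@H](O[Si](C)(C)C(C)(C)C)CC[C@]2(C)C[C@H]1O.[K+] | intermediate (not isolated)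
30 | methyl 8β-hydroxy-3β-(tert-butyldimethylsilyloxy)eudesma-4,11(13)-dien-12-oate | C=C(C(=O)OC)[C@H]1CC2=C(C)[C@@H](O[Si](C)(C)C(C)(C)C)CC[C@]2(C)C[C@H]1O | intermediate
31 | acetic anhydride | CC(=O)OC(C)=O | starting material
32 | methyl 8β-acetoxy-3β-(tert-butyldimethylsilyloxy)eudesma-4,11(13)-dien-12-oate | C=C(C(=O)OC)[C@H]1CC2=C(C)[C@@H](O[Si](C)(C)C(C)(C)C)CC[C@]2(C)C[C@H]1OC(C)=O | intermediate
33 | methyl 8β-acetoxy-3β-hydroxyeudesma-4,11(13)-dien-12-oate | C=C(C(=O)OC)[C@H]1CC2=C(C)[C@@H](O)CC[C@]2(C)C[C@H]1OC(C)=O | intermediate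
34 | (E)-3-methylpent-2-enoic acid | CC/C(C)=C/C(O)=O | starting material
35 | methyl 8β-acetoxy-3β-[(E)-3-methylpent-2-enoyloxy]eudesma-4,11(13)-dien-12-oate (3S,7R,8R,10R) | C=C(C(=O)OC)[C@H]1CC2=C(C)[C@@H](OC(=O)/C=C(\C)CC)CC[C@]2(C)C[C@H]1OC(C)=O | target

**Step count and risks**

Total step count: 21. Longest linear sequence: 21 steps (1 → 35; 34 is bought and enters in the last step).

The three steps most likely to fail:

1. Step 13 (carbene ring enlargement). The carbene may add too slowly to the crowded tetrasubstituted enol ether. Desilylation by tert-butoxide, base-induced reactions of the lactone, or collapse of the adduct to a dibromomethyl ketone could then win over ring enlargement. Fallback, setting out from 17 and returning at 20: cyclopropanation of 17 with Et2Zn/CH2I2 (Simmons–Smith reaction in the Furukawa form) would give the siloxycyclopropane F1. FeCl3 in DMF (Ito–Saegusa oxidative opening of the C3–C5 bond) would give the ring-enlarged β-chloro ketone F2, and NaOAc in MeOH would eliminate HCl to the 4-unsubstituted enone F3. Addition of Br2 would give the 4,5-dibromo ketone F4, from which Et3N would remove HBr to give 20. The inserted carbon then comes from a zinc carbenoid and the ring opens by a radical path instead of a cationic one.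

2. Step 10 (benzoin closure of ring A). The Breslow intermediate may fail to add to the hindered ketone next to the quaternary C10, so that aldol closure through C6 or self-condensation of the aldehyde takes over. Fallback, setting out from 13 and returning at 16: KN(SiMe3)2/PhNTf2 would convert the ketone of 13 into the C5 enol triflate F5 (only C6 can enolise). Ruthenium-catalysed hydration as in step 9 would give the triflate aldehyde F6. An intramolecular Nozaki–Hiyama–Kishi reaction (CrCl2, NiCl2 cat., DMF) would join C5 to C3 and give the allylic alcohol F7, and Dess–Martin oxidation would give the enone 16.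

3. Step 18 (opening of the methylene lactone). The cis-hydroxy ester may re-close to the lactone, or hydroxide or the C8 hydroxyl may add to the exocyclic methylene group. Fallback, setting out from 24 and returning at 32: the Mannich base 26 would be isolated after the first operation of step 17, so that the methylene group stays masked. KOH would open its lactone to the potassium amino carboxylate F8, and excess MeI in DMF would esterify the carboxylate and quaternise the amine to the ammonium hydroxy ester F9. Ac2O/Et3N/DMAP would then acetylate O8 and release the acrylate by β-elimination of trimethylamine, giving 32.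

Further compounds
F1 | step 13 | siloxycyclopropane (CH2 bridging C3 and C5 of 17) | CC[Si](CC)(CC)OC12CC[C@]3(C)C[C@H]4OC(=O)C[C@H]4CC13C2
F2 | step 13 | 5-chloro-3-oxo-13,15-dinoreudesman-8β,12-olide | O=C1C[C@H]2CC3(Cl)CC(=O)CC[C@]3(C)C[C@H]2O1
F3 | step 13 | 3-oxo-13,15-dinoreudesm-4-en-8β,12-olide | O=C1C[C@H]2CC3=CC(=O)CC[C@]3(C)C[C@H]2O1
F4 | step 13 | 4,5-dibromo-3-oxo-13,15-dinoreudesman-8β,12-olide | O=C1C[C@H]2CC3(Br)C(Br)C(=O)CC[C@]3(C)C[C@H]2O1
F5 | step 10 | (3aS,6R,7aR)-6-methyl-2-oxo-6-(prop-2-yn-1-yl)-2,3,3a,6,7,7a-hexahydro-1-benzofuran-5-yl trifluoromethanesulfonate | FC(F)(F)S(=O)(=O)OC1=C[C@@H]2CC(=O)O[C@@H]2C[C@@]1(C)CC#C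
F6 | step 10 | (3aS,6R,7aR)-6-methyl-2-oxo-6-(3-oxopropyl)-2,3,3a,6,7,7a-hexahydro-1-benzofuran-5-yl trifluoromethanesulfonate | FC(F)(F)S(=O)(=O)OC1=C[C@@H]2CC(=O)O[C@@H]2C[C@@]1(C)CCC=O
F7 | step 10 | 5-hydroxy-7a-methyl-3,3a,5,6,7,7a,8,8a-octahydro-2H-indeno[5,6-b]furan-2-one (C3 allylic alcohol, either epimer) | OC1CC[C@]2(C)C[C@H]3OC(=O)C[C@H]3C=C12
F8 | step 18 | potassium 13-(dimethylamino)-8β-hydroxy-3β-(tert-butyldimethylsilyloxy)eudesm-4-en-12-oate | CN(C)CC(C(=O)[O-])[C@H]1CC2=C(C)[C@@H](O[Si](C)(C)C(C)(C)C)CC[C@]2(C)C[C@H]1O.[K+]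
F9 | step 18 | methyl 8β-hydroxy-3β-(tert-butyldimethylsilyloxy)-13-(trimethylammonio)eudesm-4-en-12-oate iodide | C[N+](C)(C)CC(C(=O)OC)[C@H]1CC2=C(C)[C@@H](O[Si](C)(C)C(C)(C)C)CC[C@]2(C)C[C@H]1O.[I-]
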